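All runs come from a simulation from invented constants, and the scatter is random.

The easy step to count is the last one. In the gamma run, with 1.9% of the starting material left at 80.0 min, target falls from 73.0% to 70.4% of the charge by 120 min. I read that fall as a first-order loss of 9.07 × 10⁻⁴ /min, and this reading carries the scatter of both values.

| setting | gamma | summer | dawn | noon | dusk | autumn |
|---|---|---|---|---|---|---|
| starting material | 22 mM | 60 mM | 5.0 mM | 40 mM | 5.0 mM | 20 mM |
| reagent in the second phase | 80 mM | 250 mM | 150 mM | 50.0 mM | 80.0 mM | 80.0 mM |
| temperature | 25 °C | 55 °C | 10 °C | 25 °C | 25 °C | 25 °C |
| remark | run made earlier |  |  |  |  |  |
| time |  | 3.0 h | 3.0 h | 3.0 h | 3.0 h | 3.0 h |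
| volume of the second phase over the first |  | 2.0 | 2.0 | 2.0 | 2.0 | 2.0 |

gamma run (percent of the starting material charged)

| time / min | target / % | starting material / % |
|---|---|---|
| 25.0 | 41.1 | 50.7 |
| 50.0 | 66.3 | 15.5 |
| 80.0 | 73.0 | 1.9 |
| 120 | 70.4 | 0.1 |

(readings scatter by 0.3 percentage points)

- in the second phase: reagent in the second phase; everything else is in the first
- charges count per volume of the first phase; a concentration in a rate is the amount of a species over the volume of its own phase; every rate counts per litre of the first phase
- the earlier runs hold the two phases in the same ratio of volumes as the flask asked about
- the earlier runs do not show what temperature does; that part of a forecast is a guess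

* the flasks put in order of amount of target, in percent of the starting material charged, best first, at 3.0 h (summer / dawn / noon / dusk / autumn)
* the same order at 20 min (summer / dawn / noon / dusk / autumn)
* the amount of target, in percent of the starting material charged of the flask you put first, at 3.0 h
* the amount of target, in percent of the starting material charged of the flask you put last, at 3.0 h

The quantity I carry is the turnover count, the loss constant times the time a flask stands, 0.163 at 25 °C over 3.0 h. The fraction of target that stands through a given count is exp of minus that count.

Two extreme versions of autumn can be solved in the head. In the clean version, the starting material becomes target at the first instant and then stands the whole time, which leaves 84.9% of the charge. In the gamma version, target reaches the highest gamma reading, 73.0% at 80.0 min, and stands for the remaining time, which leaves 66.7%.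

The gap between these versions opens early. By 80.0 min the gamma balance of target and starting material is short by 25.1%, and the selectivity to 25.0 min, target over starting material consumed, reads 83.4%. The shortfall grows faster between the first two readings, by 0.00400 /min of the charge, than between the last two, by 0.00110 /min, so I suspect a loss that needs starting material and target together.

Autumn has 20 mM of starting material against 22 mM in gamma and 80.0 mM of reagent in the second phase against 80 mM, so I place it close to 66.7%. Dusk has a quarter of the autumn charge, so I place it between the versions. Noon has twice the autumn charge and 50.0 mM of reagent in the second phase against 80.0 mM, so I place it below 66.7%. Temperature is my guess. Dawn has the charge of dusk, 150 mM of reagent in the second phase and 10 °C, which should shrink the count, so I put dawn first, above 84.9%. Summer has 60 mM of starting material and 55 °C, which should swell the count, so I put summer last.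

The forecast gives dawn > dusk > autumn > noon > summer at 3.0 h and summer > dusk > autumn > noon > dawn at 20 min, with 80% (68% to 90%) first and 8% (0% to 35%) last, and says of summer, “so it should overcook”.

The flasks come out as dawn > dusk > autumn > noon > summer at 3.0 h, with 96.0% in dawn and 0% in summer, and as dusk > dawn > autumn > summer > noon at 20 min.

    target → over-reaction product (k = 0.00150 /min, Ea = 105 kJ/mol)
    starting material + reagent in the reaction phase → target (k = 5.70 /M/min, Ea = 38.0 kJ/mol)
    reagent in the reaction phase ⇌ reagent in the second phase, rate k3*([reagent in the reaction phase] - [reagent in the second phase]/K3) per volume of the first phase (partition coefficient = 1.70, kL = 0.0390 /min)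
    starting material + target → side product (k = 0.480 /M/min, Ea = 44.0 kJ/mol)
    (constants at 25 °C)

Autumn holds 66.0% of target against my 66.7%, with 17.1% in side product. Dusk stands at 87.0% of target at 1.50 h with 0.135% of starting material left, and the count of the remaining time, 0.0816, carries that to 80.2%, while dusk holds 76.1% at 3.0 h.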